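Two captures compete here. A flask holds starting material at 0.10 M and second nucleophile at 0.200 M under gas held at 18 mM, with none of it dissolved at the start. The larch run, this same flask followed so far, reads with a scatter of 0.5 percentage points:

larch run (percent of the starting material charged)

| time / s | other capture product / % | target / % |
|---|---|---|
| 10.0 | 31.0 | 5.3 |
| 25.0 | 48.7 | 10.7 |
| 50.0 | 55.7 | 11.7 |
| 80.0 | 56.8 | 11.5 |

(standard deviation of a reading: 0.5 percentage points)

1. ratio of other capture product to target at 0.50 s
2. ratio of other capture product to target at 4.0 min
3. which of other capture product and target there is more of at 4.0 min

Start with the main step alone. With [second nucleophile] taken at its charge and the target's capture taken as steady, the ratio of other capture product to target is proportional to [second nucleophile]. The last reading gives that ratio as 4.94, which divided by the charge is 24.7 M⁻¹.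

Add one process. Each other capture product uses up a second nucleophile, so [second nucleophile] falls during the run. Its halfway value, the charge less half of what the other capture product has used, is 0.172 M. The final ratio divided by this halfway [second nucleophile] is the capture quotient 28.8 M⁻¹, a selectivity factor read from the larch run and carrying its scatter.

Add the rest. Gas enters from nothing, and the first reading's ratio of 5.85 stands above the plateau. This reckoning expects the ratio at 0.50 s to lie beyond that reading, but gives it no figure. Both products are flat from 50.0 s within the scatter, so it commits to about 4.94 at 4.0 min.

The forecast gives 40 at 0.50 s, 5 at 4.0 min and other capture product ahead, on the ground that “little gas has dissolved”.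

The flask gives 16.1 at 0.50 s and 4.62 at 4.0 min, with other capture product ahead at 56.2% against 12.2% of target. The forecast's early ratio stands 2.48 times the flask's.

    starting material → intermediate (k = 0.0760 s⁻¹)
    first nucleophile + intermediate → target (k = 950 M⁻¹ s⁻¹)
    second nucleophile + intermediate → other capture product (k = 240 M⁻¹ s⁻¹)
    intermediate → solvolysis product (k = 23.0 s⁻¹)
    gas ⇌ first nucleophile, rate k5*(csat - [first nucleophile]) (kL = 0.820 s⁻¹)
    2 first nucleophile → homo dimer (k = 34.0 M⁻¹ s⁻¹)

At 2.00 min the flask holds [second nucleophile] at 0.144 M and [first nucleophile] at 0.00989 M, which puts capture by the second nucleophile, per intermediate, at 3.67 times capture by the first, and the quotient 28.8 M⁻¹ times the flask's halfway [second nucleophile] of 0.172 M gives 4.95 beside its 4.62. The neighbour flask charged with 0.050 M of second nucleophile ends with 22.3% other capture product and a halfway [second nucleophile] of 0.0389 M, for which the quotient gives 1.12, and that flask stands at 1.04.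

The data stem from a simulated flask with constants of no real substance.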